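**Assumptions:** (S)-Wieland–Miescher ketone and methyl 4-bromofuran-2-carboxylate (a furoic-acid/furfural-derived heteroaromatic) are commercial. Decalin numbering follows drimane/avarane practice: C4 carries the ring-B methyl and C4=C3 is the alkene, C5 is the angular quaternary carbon, and C8 is the quaternary carbon bearing the CH2 side chain. C1′–C5′ label the cyclopentenone ring, with C1′ carrying OH/CO2Me and C5′ bonded to the CH2 linker.

## Retrosynthetic overview
1. The last step forms the cyclopentenone by dearomatising a 2-furylcarbinol, a Piancatelli-type 4π ring contraction. The furan carries a 3-OMe and a 5-CO2Me, so the fully substituted 2-methoxy-4-hydroxy-4-carbomethoxy-cyclopentenone forms in one step with OH trans to the CH2 side chain.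
2. The furylcarbinol comes from 5-lithio-4-methoxyfuran-2-carboxylate plus the decalinyl-acetaldehyde.
3. The aldehyde comes from the quaternary C8 ester, made by Me-cuprate addition to an alkylidene ester from the α face, anti to the 9β-Me.
4. The 9β-methyl comes from α-face hydrogenation of a C9 exocyclic methylene. C10-H comes from a Birch-type reduction, and the ring-B Δ3 alkene from the C1 ketone of (S)-Wieland–Miescher ketone.
5. Ring order: both decalin rings come pre-formed from the Wieland–Miescher ketone, and the cyclopentenone ring is formed last.

## Forward route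

**Step 1**
Reactants: 1, (S)-Wieland–Miescher ketone, (8aS)-8a-methyl-3,4,8,8a-tetrahydronaphthalene-1,6(2H,7H)-dione
Product: 2, tertiary carbinol, (8aS)-1-hydroxy-1,8a-dimethyl-hexahydronaphthalen-6(7H)-one (C1 epimers)
Conditions: MeMgBr (1.05 equiv), THF, −78 °C
Reagents that add atoms: methylmagnesium bromide, C[Mg]Br
Why: Grignard 1,2-addition goes to the more electrophilic saturated C1 ketone, since the enone carbonyl is deactivated by conjugation. The C1 configuration is irrelevant because both epimers give the same alkene in the next step.

**Step 2**
Reactants: 2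
Product: 3, (R)-1,8a-dimethyl-3,4,8,8a-tetrahydronaphthalen-6(7H)-one (trisubstituted ring-B alkene, enone intact)
Conditions: Burgess reagent, PhH, 50 °C
Reagents that add atoms: none
Why: Burgess syn-elimination of the tertiary alcohol can only use the C2 hydrogens (C8a is quaternary), giving the ring-B C4=C3 alkene without a carbocation. This avoids a Wagner–Meerwein methyl shift next to the quaternary centre, and the angular stereocentre is untouched.

**Step 3**
Reactants: 3
Product: 4, trans-fused C8 ketone with 5β-Me, 10α-H, Δ3-4-Me alkene and C9-CH2NMe2
Conditions: Li, NH3(l)/THF, −78 °C; remove NH3; then [CH2=NMe2]+ I−, THF, −78 °C to rt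
Reagents that add atoms: Eschenmoser's salt, C=[N+](C)C.[I-]
Why: Dissolving-metal (Birch-type) enone reduction protonates C10 axially from the α face, giving the trans ring fusion (C10-H anti to the C5 methyl). It also gives the regiodefined C8/C9 lithium enolate, which is trapped at C9 by Mannich aminomethylation. The C9 configuration is erased in step 5.

**Step 4**
Reactants: 4
Product: 5, ethyl 2-(C8-ylidene)acetate bearing C9-CH2NMe2 (E/Z mixture)
Conditions: (EtO)2P(O)CH2CO2Et, NaH, THF, 0 °C to reflux
Reagents that add atoms: triethyl phosphonoacetate, CCOC(=O)CP(=O)(OCC)OCC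
Why: Horner–Wadsworth–Emmons olefination of the ketone; the tertiary amine and the trisubstituted alkene are inert. E/Z geometry does not matter because C8 becomes sp3 in step 7.

**Step 5**
Reactants: 5
Product: 6, cross-conjugated dienoate ethyl 2-(9-methylene-C8-ylidene)acetate
Conditions: MeI (excess), CH2Cl2, rt; then DBU, THF, 60 °C
Reagents that add atoms: none (the MeI methyl leaves as NMe3)
Why: Quaternisation of the amine, then DBU removes the vinylogously acidic C9-H and expels NMe3 (Hofmann-type vinylogous E1cB). This gives the exocyclic C9=CH2 regiospecifically. It also avoids a Michael-acceptor α-methylene ketone during the olefination in step 4.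

**Step 6**
Reactants: 6
Product: 7, ethyl 2-[(9β-methyl)-C8-ylidene]acetate with 5β-Me, 10α-H
Conditions: H2 (1 atm), RhCl(PPh3)3 (10 mol %), benzene, rt
Reagents that add atoms: none (H2 only)
Why: Proposed new method: Rh–H adds to the least hindered 1,1-disubstituted terminal alkene of the diene, leaving the enoate and the hindered ring-B alkene untouched. The axial 5β-methyl blocks the β face at C9 (1,3-diaxial), so H is delivered from the α face and the new CH3 ends up β-axial. This is the kinetic 9β-methyl, not the thermodynamic one; the closest precedent is face-selective hydrogenation of 4-methylene-5α-steroids.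

**Step 7**
Reactants: 7
Product: 8, ethyl 2-[(5S,8?,9?,10?)-4,5,8,9-tetramethyl-decalin-8-yl]acetate, the target decalin with C8 quaternary (8α-Me, 8β-CH2CO2Et)
Conditions: MeMgBr, CuBr·SMe2, TMSCl, HMPA, THF, −78 °C to 0 °C
Reagents that add atoms: methylmagnesium bromide, C[Mg]Br
Why: Cu-catalysed conjugate addition to a β,β-disubstituted enoate builds the quaternary centre. Axial attack at C8 occurs from the α face, anti to the 9β-methyl and the 5β-methyl, which sets the methyl α-axial and the CH2CO2Et β-equatorial as in the target.

**Step 8**
Reactants: 8
Product: 9, aldehyde O=CC[C@@]1(C)CC[C@]2(C)C(C)=CCC[C@H]2[C@H]1C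
Conditions: DIBAL-H (1.1 equiv), CH2Cl2, −78 °C
Reagents that add atoms: none
Why: Partial ester reduction stops at the aldehyde at low temperature. No stereocentre is affected.

**Step 9**
Reactants: 10, methyl 4-bromofuran-2-carboxylate (commercial heteroaromatic)
Product: 11, methyl 4-methoxyfuran-2-carboxylate
Conditions: NaOMe (3 equiv), CuBr (10 mol %), MeOH/DMF, 90 °C
Reagents that add atoms: sodium methoxide, C[O-].[Na+]
Why: Cu-catalysed Ullmann-type methoxylation of a heteroaryl bromide, as in the standard 3-bromothiophene to 3-methoxythiophene conversion. The methyl ester is unchanged.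

**Step 10**
Reactants: 11 and 9
Product: 12, methyl 5-[1-hydroxy-2-(decalinyl)ethyl]-4-methoxyfuran-2-carboxylate (carbinol epimers)
Conditions: LiTMP (1.05 equiv), THF, −78 °C, 20 min; then 9, −78 °C to 0 °C
Reagents that add atoms: none (LiTMP is only a base)
Why: Directed metalation at C5 (α to oxygen and ortho to OMe), then 1,2-addition to the aldehyde. The carbinol stereocentre is irrelevant because it is lost as a cation in step 11.

**Step 11**
Reactants: 12
Product: 13, dysidenone A
Conditions: Dy(OTf)3 (5 mol %), MeCN/H2O (20:1), 60 °C
Reagents that add atoms: water, O (net isomerisation; the carbinol oxygen leaves as water and water supplies the C1′–OH)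
Why: Proposed new method: Piancatelli rearrangement of an electron-poor, 3-OMe-stabilised furfuryl cation. Water adds at C5 of the furan and the ring opens. Conrotatory 4π electrocyclisation then closes the cyclopentenone, with the furan O becoming the C4′ carbonyl and the OMe-bearing carbon becoming C3′, giving the 2-methoxy enone. Torquoselectivity puts the C1′–OH trans to the C5′ side chain, so CO2Me is cis to the side chain, as in the target. The two new ring stereocentres are set relative to each other, but only weakly relative to the decalin (remote 1,3-induction). The diastereomers are separated by chromatography; mild Lewis acid and 60 °C are chosen to spare the ring-B alkene.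

## Compound list
1 | (S)-Wieland–Miescher ketone | C[C@]12CCC(=O)C=C1CCCC2=O | starting material
2 | C1-methyl tertiary carbinol | C[C@]12CCC(=O)C=C1CCCC2(C)O | intermediate
3 | (R)-1,8a-dimethyl octalone (ring-B alkene, enone) | C[C@]12CCC(=O)C=C1CCC=C2C | intermediate
4 | trans-decalone with C9-CH2NMe2 | O=C1CC[C@]2(C)C(C)=CCC[C@H]2[C@@H]1CN(C)C | intermediate
5 | ethyl alkylidene-acetate with C9-CH2NMe2 | CCOC(=O)C=C1CC[C@]2(C)C(C)=CCC[C@H]2[C@@H]1CN(C)C | intermediate
6 | cross-conjugated dienoate | CCOC(=O)C=C1CC[C@]2(C)C(C)=CCC[C@H]2C1=C | intermediate
7 | 9β-methyl alkylidene ester | CCOC(=O)C=C1CC[C@]2(C)C(C)=CCC[C@H]2[C@H]1C | intermediate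
8 | quaternary C8 ethyl ester | CCOC(=O)C[C@@]1(C)CC[C@]2(C)C(C)=CCC[C@H]2[C@H]1C | intermediate
9 | decalinyl-acetaldehyde | O=CC[C@@]1(C)CC[C@]2(C)C(C)=CCC[C@H]2[C@H]1C | intermediate
10 | methyl 4-bromofuran-2-carboxylate | COC(=O)c1cc(Br)co1 | starting material
11 | methyl 4-methoxyfuran-2-carboxylate | COC(=O)c1cc(OC)co1 | intermediate
12 | furfuryl alcohol (carbinol epimers) | COC(=O)c1cc(OC)c(o1)C(O)C[C@@]1(C)CC[C@]2(C)C(C)=CCC[C@H]2[C@H]1C | intermediate
13 | dysidenone A | COC(=O)[C@]1(O)C=C(OC)C(=O)[C@@H]1C[C@@]1(C)CC[C@]2(C)C(C)=CCC[C@H]2[C@H]1C | target

## Totals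
- Total steps: 11.
- Longest linear sequence: 10 (steps 1–8, 10, 11).

**Three steps most likely to fail**

1. **Step 11 (Piancatelli on the deactivated 3-OMe/5-CO2Me furan, with poor diastereoselectivity at C1′/C5′ against the decalin).**
   - Fallback, a different approach: hydrolyse 8 to the acid and do an Ag+/persulfate decarboxylative radical alkylation of 2-hydroxy-5-methoxy-1,4-benzoquinone.
   - Then contract the ring by a benzilic-ester rearrangement (NaOMe/MeOH) to give the cyclopentenone.
2. **Step 6 (kinetic α-face hydrogenation to the axial 9β-methyl).**
   - Fallback, a different approach: rebuild the decalin by an intramolecular Diels–Alder reaction of a triene whose C8/C9 stereocentres are fixed in the acyclic precursor.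
3. **Step 7 (conjugate methylation to form the quaternary centre next to a tertiary one).**
   - Fallback, a different acceptor strategy: use a more electrophilic alkylidene-malonate acceptor (Lehnert–Knoevenagel of the C8 ketone), add Me2CuLi, then decarboxylate (Krapcho) and reduce to the aldehyde.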